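Read at 5.00 h, the south run holds 19.8 % of side product B (B from here on) and 10.8 % of target, while the east run, charged with more reagent, holds 19.7 % and 14.2 % at that same time.

| flask | substrate | reagent | temperature | remark | time |
|---|---|---|---|---|---|
| south | 11 mM | 5.5 mM | 0 °C | run made earlier |  |
| north-east | 11 mM | 3.7 mM | 11 °C | run made earlier |  |
| east | 11 mM | 8.2 mM | 0 °C | run made earlier |  |
| delta | 11 mM (fed, over 50 min) | 5.50 mM | 5 °C | all else is in the flask from the start; the feed brings no volume worth counting | 8.0 h |
| zeta | 11 mM (in portions, 4, over 3.0 h) | 5.50 mM | 5 °C | first portion at the start, last at 3.0 h | 8.0 h |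
| beta | 11 mM | 5.50 mM (fed, over 3.0 h) | 5 °C | all else is in the flask from the start; the feed brings no volume worth counting | 8.0 h |
| epsilon | 11 mM | 5.50 mM | 5 °C | everything together at the start | 8.0 h |
| theta | 11 mM | 5.50 mM |  | everything together at the start at −35 °C, warmed to 5 °C at 3.0 h | 8.0 h |
| gamma | 11 mM | 5.50 mM (fed, over 3.0 h) |  | the addition at −35 °C, then warmed to 5 °C; the feed brings no volume worth counting | 8.0 h |

| run | time / h | side product B / % | target / % |
|---|---|---|---|
| south | 0.250 | 1.7 | 0.1 |
| south | 0.667 | 4.6 | 3.0 |
| south | 1.33 | 7.8 | 2.8 |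
| south | 2.00 | 10.9 | 5.1 |
| south | 3.00 | 14.8 | 7.7 |
| south | 4.00 | 16.7 | 8.4 |
| south | 5.00 | 19.8 | 10.8 |
| north-east | 0.417 | 6.3 | 1.5 |
| north-east | 1.33 | 13.2 | 4.3 |
| north-east | 2.50 | 17.7 | 6.5 |
| north-east | 3.00 | 18.5 | 7.6 |
| north-east | 5.00 | 20.5 | 9.2 |
| north-east | 6.00 | 20.9 | 9.4 |
| north-east | 8.00 | 20.5 | 9.8 |
| east | 0.417 | 3.3 | 1.9 |
| east | 1.33 | 8.2 | 5.8 |
| east | 2.50 | 13.3 | 9.1 |
| east | 3.00 | 13.9 | 9.7 |
| east | 5.00 | 19.7 | 14.2 |
| east | 6.00 | 20.8 | 17.0 |
| east | 8.00 | 23.3 | 18.6 |

(scatter of a reading: 0.5 percentage points)

- the flask that comes out highest in amount of side product B, in percent of the substrate charged, or "all alike" when all lie within 1.5 percentage points (delta / zeta / beta / epsilon / theta / gamma / all alike)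
- side product B at the end, in percent of the substrate charged, delta
- side product B at the end, in percent of the substrate charged, zeta
- side product B at the end, in percent of the substrate charged, beta
- side product B at the end, in percent of the substrate charged, epsilon
- side product B at the end, in percent of the substrate charged, theta
- side product B at the end, in percent of the substrate charged, gamma

- percent here means substrate units held: one side product B counts as two
- a reading or a percentage of target counts all its forms, free or not

What does reagent do to B? Nothing these two runs can show: 19.8 % against 19.7 %.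

And to target? Reagent went up by a factor 1.49, target by 1.31. That is roughly in step, given the scatter.

So what do you carry forward? The B held divided by the target held, read at one time. That quotient still moves along a run: in the east run it falls from 1.74 at 0.417 h to 1.25 at 8.00 h. So I compare south and east at 5.00 h, where it goes roughly as one over reagent. South gives 10.1 mM for h, the B held per target held, times the reagent charged, which is a selectivity factor at this substrate charge. East gives 11.4 mM.

Is that safe at 5 °C? Not quite. North-east, at 11 °C, gives 7.74 mM, lower than south, so I treat the south figure as rough.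

Then which flask? Epsilon should end near 1.83 B per target. Beta has on average about half its reagent during the 3.0 h feed and all of it afterwards, which is 0.812 of the charge averaged over 8.0 h. That gives 2.26, more B per target than epsilon. That ratio gives no amount of B, though, and south and east held B alike at 5.00 h, so h ranks no flask by B; I expect beta and epsilon close, and theta and gamma I have not reckoned. Feeding substrate I cannot price, since south, north-east and east each held 11 mM.

The forecast names epsilon, with delta 18.5 %, zeta 12 %, beta 20 %, epsilon 23.5 %, theta 22 % and gamma 21 %, holding that “Feeding reagent starves B only slightly”.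

The flasks end with B at delta 22.7 %, zeta 19.2 %, beta 25.6 %, epsilon 23.8 %, theta 21.8 % and gamma 21.8 %, so beta stands highest.

    substrate + reagent ⇌ target (K = 6300 L mol⁻¹, k = 8.63 L mol⁻¹ h⁻¹, Ea = 54.0 kJ mol⁻¹, ΔH = −13.0 kJ mol⁻¹)
    substrate → side product A (k = 0.104 h⁻¹, Ea = 98.0 kJ mol⁻¹)
    2 substrate → side product B (k = 4.93 L mol⁻¹ h⁻¹, Ea = 50.0 kJ mol⁻¹)
    crystals ⇌ target, rate k4*(cs4 - [target]) while solid is left; crystals form when [target] > cs4 (solubility = 4.50 mM, k = 10.6 h⁻¹)
    target ⇌ isomer of the product (K = 0.928, k = 0.0124 h⁻¹, Ea = 97.0 kJ mol⁻¹, ΔH = −26.0 kJ mol⁻¹)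
    (constants at 5 °C)

Beta ends with 10.8 % of target, less than the 14.2 % in epsilon, which makes 2.37 B per target in beta against the reckoned 2.26. Take h to one further flask, like zeta but charged with 22 mM of reagent. There h gives 0.459 B per target. That flask ends with 11.5 % of B and 42.9 % of target, all its forms counted, a ratio of 0.268.

The readings were computed for substances that don't exist, and the scatter is random.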